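A millimolar of catalyst was my unit of account for this flask. Free catalyst turns starting material into open intermediate and back, and it joins open intermediate to coupling partner to give product.

the same everywhere: starting material 0.20 M; impurity 0.17 mM

|  | coupling partner | capture agent | free catalyst | remark | time |
|---|---|---|---|---|---|
| Thursday's | 1.2 equiv | 4 mM | 0.7 mol% (in portions, 4) | run made earlier; portions every 0.60 s |  |
| Sunday's | 1.2 equiv | 4 mM | 1.1 mol% (in portions, 4) | run made earlier; portions every 0.60 s |  |
| flask | 1.20 equiv | 4.00 mM | 0.5 mol% (in portions, 4) | the portions of free catalyst follow each other after 0.60 s, the first at the start | 6.0 min |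

| run | time / min | starting material / % | product / % | open intermediate / % |
|---|---|---|---|---|
| Thursday's | 0.250 | 43.0 | 13.0 | 40.9 |
| Thursday's | 0.667 | 42.6 | 13.9 | 42.0 |
| Thursday's | 1.50 | 42.2 | 13.4 | 41.5 |
| Thursday's | 4.00 | 43.6 | 13.0 | 41.6 |
| Sunday's | 0.417 | 38.7 | 21.5 | 37.6 |
| Sunday's | 1.33 | 39.5 | 20.6 | 37.3 |
| Sunday's | 2.50 | 39.7 | 20.7 | 37.9 |
| Sunday's | 4.00 | 39.6 | 20.8 | 37.9 |

(each reading ± 0.5 percentage points)

1. share of the starting material used up at 6.0 min
2. product at 6.0 min, in percent of the starting material charged
3. open intermediate at 6.0 min, in percent of the starting material charged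

I built the flask up one process at a time. First I took the two catalysed steps. The ratio of open intermediate to starting material read 0.954 in Thursday's run and 0.957 in Sunday's, so I treated that pair as equilibrated.

Then I added the death of the catalyst. Thursday's product read 13.0% at 0.250 min and 13.0% at 4.00 min, so I stopped counting time and counted catalyst.

Then I added the impurity, which I assumed takes catalyst one for one. The first portion of this flask, 0.250 mM, is more than the 0.17 mM of impurity. I let S be the surviving catalyst, the catalyst charged minus the impurity charged, and g the mean product per millimolar of S.

Thursday's: S = 1.23 mM, product per S = 0.108 mM⁻¹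

Sunday's: S = 2.03 mM, product per S = 0.103 mM⁻¹

Mean: g = 0.106 mM⁻¹

This flask: S = 0.830 mM, product = g × S = 8.77%

Last I added the capture agent, 2.00% of the starting material. Reckoning that as ending up trapped intermediate, I had 89.2% to share between starting material and open intermediate.

The forecast said “the catalyst dies within seconds”. It gave conversion 54.7% (52% to 56.5%), product 9.5% (8.3% to 10.6%) and open intermediate 43.1% (40.5% to 44.5%). My product stood below its number, inside its range.

The flask gave conversion 54.2%, product 8.75% and open intermediate 43.4%.

    free catalyst + impurity → spent catalyst B (k = 89000 L mol⁻¹ s⁻¹)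
    open intermediate + capture agent → trapped intermediate (k = 6.90 L mol⁻¹ s⁻¹)
    coupling partner + free catalyst + open intermediate → free catalyst + product (k = 310 L² mol⁻² s⁻¹)
    starting material + free catalyst ⇌ free catalyst + open intermediate (K = 0.990, k = 950 L mol⁻¹ s⁻¹)
    free catalyst → spent catalyst A (k = 0.260 s⁻¹)

In this flask free catalyst read 0% at 6.00 min, with 17.0% of the charge as spent catalyst B and 83.0% as spent catalyst A, which is S over the charge, 83.0%. The forecast's near-equal split of starting material and open intermediate held in this flask, and a neighbour flask with less catalyst shows a change that breaks such a split. At 0.12 mol% its S was 0.0700 mM, and it held 79.8% starting material against 18.0% open intermediate, with product 0.204%. Ten times the time changed nothing in this flask: at 60.0 min it stood at conversion 54.2%, product 8.75% and open intermediate 43.4%.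

The earlier runs and the new flask are calculated for substances that don't exist; noise was put on by code.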